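**Retrosynthetic overview**
1. The target is the (7S,8R)-erythro 8-O-4′ aryl ether of an all-trans (1S,2S,3R)-1-aryl-2,3-dimethyltetralin. The last C–C disconnection is the tetralin C1–aryl bond, made by a Ni/photoredox deoxygenative cross-coupling of a 1-tetralol with an aryl bromide that already carries the complete side chain.
2. The tetralol comes from a tetralone, made by intramolecular Friedel–Crafts acylation of a (2S,3R)-4-aryl-2,3-dimethylbutanoic acid. This is the only ring formed, and it is closed before fragment union. The aryl–CH2 bond comes from a Negishi coupling of the zinc reagent of a trans-dimethyl-γ-butyrolactone-derived iodo ester.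
3. The side-chain aryl bromide comes from Mitsunobu etherification of ethyl (S)-lactate (C8, inversion), then Weinreb amide, aryl Grignard addition and chelation-controlled ketone reduction (C7).
4. All three guaiacyl rings come from one 4-bromoguaiacol unit made from catechol. C3 comes from asymmetric hydrogenation of 4-methylbutenolide and C2 from trans-selective lactone methylation.

Assumption: in step 4 the BINAP antipode is the one that gives the (S)-lactone; I have not fixed which antipode that is, so it must be assigned by optical rotation of this known compound.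

---

**Step 1**
Reactants: 1 catechol
Product: 2 guaiacol (2-methoxyphenol)
Conditions: MeI (1.0 equiv), Li2CO3, DMF, 55 °C
Reagents that add atoms: iodomethane, CI
Why: Weak-base Williamson mono-O-methylation; Li2CO3 ionises only the first catechol OH, so the monoether is the main product (unreacted catechol is recycled).

**Step 2**
Reactants: 2 guaiacol
Product: 3 4-bromo-2-methoxyphenol
Conditions: Bu4NBr3, CH2Cl2/MeOH, rt
Reagents that add atoms: tetrabutylammonium tribromide (Bu4N+ Br3−, written as the Br−·Br2 adduct), CCCC[N+](CCCC)(CCCC)CCCC.[Br-].BrBr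
Why: Electrophilic aromatic bromination; the free OH is the stronger director and the bulky tribromide delivers Br para to it.

**Step 3**
Reactants: 3 4-bromo-2-methoxyphenol
Product: 4 1-(benzyloxy)-4-bromo-2-methoxybenzene
Conditions: BnBr, K2CO3, DMF, rt
Reagents that add atoms: benzyl bromide, BrCc1ccccc1
Why: Williamson etherification; the benzyl ether serves as the phenol protecting group for both the ring-A and the tetralin-ring building blocks.

**Step 4**
Reactants: 5 4-methylfuran-2(5H)-one
Product: 6 (S)-4-methyldihydrofuran-2(3H)-one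
Conditions: H2 (100 atm), Ru(OAc)2(BINAP) (antipode giving (S)-6), CH2Cl2, 50 °C
Reagents that add atoms: none
Why: Ru–BINAP asymmetric hydrogenation of a β-substituted butenolide; the catalyst sets the β-methyl stereocentre, which becomes tetralin C3.

**Step 5**
Reactants: 6 (S)-4-methyldihydrofuran-2(3H)-one
Product: 7 (3S,4S)-3,4-dimethyldihydrofuran-2(3H)-one (trans)
Conditions: LDA, THF, −78 °C; MeI, −78 °C
Reagents that add atoms: iodomethane, CI
Why: Lactone enolate alkylation; MeI approaches the planar enolate anti to the β-methyl group, giving the trans-dimethyl lactone (future tetralin C2).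

**Step 6**
Reactants: 7 (3S,4S)-3,4-dimethyldihydrofuran-2(3H)-one
Product: 8 ethyl (2S,3S)-4-iodo-2,3-dimethylbutanoate
Conditions: TMSI, CH2Cl2, rt; then EtOH
Reagents that add atoms: iodotrimethylsilane, C[Si](C)(C)I; ethanol, CCO
Why: Silyl-iodide lactone cleavage (iodide SN2 at the O-activated γ-CH2) followed by alcoholysis of the silyl ester; neither stereocentre is touched.

**Step 7**
Reactants: 8 ethyl (2S,3S)-4-iodo-2,3-dimethylbutanoate; 4 1-(benzyloxy)-4-bromo-2-methoxybenzene
Product: 9 ethyl (2S,3R)-4-[4-(benzyloxy)-3-methoxyphenyl]-2,3-dimethylbutanoate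
Conditions: 8, Zn dust (TMSCl/BrCH2CH2Br-activated), LiCl, THF, 40 °C; then 4, Pd(OAc)2 (2 mol %), SPhos (4 mol %), THF, 50 °C
Reagents that add atoms: none
Why: Negishi C(sp3)–C(sp2) coupling; the ester-tolerant primary alkylzinc couples with the electron-rich aryl bromide under Pd/SPhos and no stereocentre is involved (the 3-descriptor changes only through CIP priorities).

**Step 8**
Reactants: 9 ethyl (2S,3R)-4-[4-(benzyloxy)-3-methoxyphenyl]-2,3-dimethylbutanoate
Product: 10 (2S,3R)-4-[4-(benzyloxy)-3-methoxyphenyl]-2,3-dimethylbutanoic acid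
Conditions: LiOH, THF/MeOH/H2O, rt; then dilute HCl
Reagents that add atoms: lithium hydroxide, [Li+].[OH-] (water, O)
Why: Ester saponification; the benzyl ether is inert and any minor α-epimerisation is corrected in step 9.

**Step 9**
Reactants: 10 (2S,3R)-4-[4-(benzyloxy)-3-methoxyphenyl]-2,3-dimethylbutanoic acid
Product: 11 (2S,3R)-7-(benzyloxy)-6-methoxy-2,3-dimethyl-3,4-dihydronaphthalen-1(2H)-one
Conditions: TFAA, CH2Cl2, 0 °C to rt; aqueous work-up, then DBU (cat.), toluene, rt
Reagents that add atoms: none
Why: Intramolecular Friedel–Crafts acylation via the mixed trifluoroacetic anhydride closes the six-membered ring para to the methoxy group, and DBU equilibrates the α-centre to the diequatorial trans-2,3-dimethyl ketone.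

**Step 10**
Reactants: 11 the tetralone
Product: 12 (1R,2S,3R)-7-(benzyloxy)-6-methoxy-2,3-dimethyl-1,2,3,4-tetrahydronaphthalen-1-ol (major; the C1 epimer is carried along)
Conditions: NaBH4, MeOH/THF, 0 °C to rt (base-washed silica for purification)
Reagents that add atoms: none
Why: Hydride reduction of the aryl ketone (axial delivery gives mainly the 1,2-trans alcohol); the C1 configuration is irrelevant because it is erased in step 16.

**Step 11**
Reactants: 3 4-bromo-2-methoxyphenol; 13 ethyl (S)-lactate
Product: 14 ethyl (R)-2-(4-bromo-2-methoxyphenoxy)propanoate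
Conditions: PPh3, DIAD, THF, 0 °C to rt
Reagents that add atoms: none
Why: Mitsunobu etherification; SN2 displacement of the activated lactate oxygen by the phenol inverts the centre cleanly, setting C8 as R.

**Step 12**
Reactants: 14 ethyl (R)-2-(4-bromo-2-methoxyphenoxy)propanoate
Product: 15 (R)-2-(4-bromo-2-methoxyphenoxy)-N-methoxy-N-methylpropanamide
Conditions: MeNH(OMe)·HCl, AlMe3, CH2Cl2, 0 °C to rt
Reagents that add atoms: N,O-dimethylhydroxylamine hydrochloride, CNOC.Cl
Why: Weinreb aminolysis with the aluminium amide is non-basic, so the α-aryloxy stereocentre is retained.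

**Step 13**
Reactants: 15 the Weinreb amide; 4 1-(benzyloxy)-4-bromo-2-methoxybenzene
Product: 16 (R)-1-[4-(benzyloxy)-3-methoxyphenyl]-2-(4-bromo-2-methoxyphenoxy)propan-1-one
Conditions: 4, Mg, THF (ArMgBr, 1.3 equiv); add to 15, THF, 0 °C; cold aq. NH4Cl
Reagents that add atoms: none
Why: Weinreb ketone synthesis; the stable Mg chelate stops at the ketone, the aryl bromide of 15 does not exchange with ArMgBr, and C8 is not enolised before the neutral quench.

**Step 14**
Reactants: 16 the α-aryloxy ketone
Product: 17 (1S,2R)-1-[4-(benzyloxy)-3-methoxyphenyl]-2-(4-bromo-2-methoxyphenoxy)propan-1-ol (erythro)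
Conditions: Zn(BH4)2, Et2O, −20 to 0 °C
Reagents that add atoms: none
Why: Cram-chelate reduction; Zn bridges the carbonyl and the α-guaiacyloxy oxygens and hydride attacks from the face of the small α-H, giving the anti (erythro) carbinol with C7 as S.

**Step 15**
Reactants: 17 the erythro alcohol
Product: 18 tert-butyl{(1S,2R)-1-[4-(benzyloxy)-3-methoxyphenyl]-2-(4-bromo-2-methoxyphenoxy)propoxy}dimethylsilane
Conditions: TBSOTf, 2,6-lutidine, CH2Cl2, 0 °C
Reagents that add atoms: tert-butyldimethylsilyl triflate, CC(C)(C)[Si](C)(C)OS(=O)(=O)C(F)(F)F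
Why: Silylation masks the benzylic carbinol so that only alcohol 12 is activated in the coupling; no stereocentre is affected.

**Step 16**
Reactants: 12 the tetralol (1.5 equiv, epimer mixture); 18 the aryl bromide
Product: 19 tert-butyl{(1S,2R)-1-[4-(benzyloxy)-3-methoxyphenyl]-2-{4-[(1S,2S,3R)-7-(benzyloxy)-6-methoxy-2,3-dimethyl-1,2,3,4-tetrahydronaphthalen-1-yl]-2-methoxyphenoxy}propoxy}dimethylsilane
Conditions: 12, N-aryl benzoxazolium tetrafluoroborate (alcohol activator, 1.4 equiv), pyridine, MTBE, rt, 15 min; then 18, NiBr2·dtbbpy (10 mol %), [Ir(ppy)2(dtbbpy)]PF6 (2 mol %), quinuclidine, MTBE/DMA, 450 nm LEDs, rt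
Reagents that add atoms: none
Why: Proposed new method: the free tetralol is condensed in situ with the benzoxazolium salt, and photocatalytic single-electron oxidation, deprotonation and β-scission of the adduct release the planar, p-methoxyaryl-stabilised C1 benzylic radical (erasing the carbinol configuration); (dtbbpy)Ni inserts into the C–Br bond of 18, captures the radical reversibly, and the product-determining C(sp3)–C(sp2) reductive elimination from Ni(III) goes through the diastereomer with Ni/aryl pseudo-equatorial and trans to the equatorial C2 methyl (all-equatorial half-chair), so both epimers of 12 converge on the (1S) diarylmethine. The closest known reactions are NHC-mediated metallaphotoredox deoxygenative arylation of aliphatic alcohols and trans-selective, stereoconvergent Ni-catalysed arylation of benzylic and 2-substituted cycloalkyl radicals; to my knowledge neither has been shown on a 2,3-disubstituted electron-rich 1-tetralol, for a diarylmethine stereocentre, or as a late fragment union.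

**Step 17**
Reactants: 19 the coupled silyl ether
Product: 20 (1S,2R)-1-[4-(benzyloxy)-3-methoxyphenyl]-2-{4-[(1S,2S,3R)-7-(benzyloxy)-6-methoxy-2,3-dimethyl-1,2,3,4-tetrahydronaphthalen-1-yl]-2-methoxyphenoxy}propan-1-ol
Conditions: TBAF, THF, 0 °C to rt
Reagents that add atoms: none
Why: Fluoride cleavage of the secondary TBS ether; aryl benzyl ethers and all stereocentres are untouched.

**Step 18**
Reactants: 20 the bis-benzyl ether
Product: 21 target, 4-[(1S,2R)-1-hydroxy-2-{4-[(1S,2S,3R)-7-hydroxy-6-methoxy-2,3-dimethyl-1,2,3,4-tetrahydronaphthalen-1-yl]-2-methoxyphenoxy}propyl]-2-methoxyphenol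
Conditions: H2 (1 atm), 10% Pd/C, EtOAc/EtOH, rt (monitored, stopped at full debenzylation)
Reagents that add atoms: none
Why: Hydrogenolysis of the two aryl benzyl ethers under neutral, low-pressure conditions, where the secondary benzylic alcohol, the alkyl aryl ether and the diarylmethine C–H are retained.

---

**Compound list**
1 | catechol | Oc1ccccc1O | starting material
2 | guaiacol | COc1ccccc1O | intermediate
3 | 4-bromo-2-methoxyphenol | COc1cc(Br)ccc1O | intermediate
4 | 1-(benzyloxy)-4-bromo-2-methoxybenzene | COc1cc(Br)ccc1OCc1ccccc1 | intermediate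
5 | 4-methylfuran-2(5H)-one | CC1=CC(=O)OC1 | starting material
6 | (S)-4-methyldihydrofuran-2(3H)-one | O=C1C[C@H](C)CO1 | intermediate
7 | (3S,4S)-3,4-dimethyldihydrofuran-2(3H)-one | O=C1[C@@H](C)[C@H](C)CO1 | intermediate
8 | ethyl (2S,3S)-4-iodo-2,3-dimethylbutanoate | CCOC(=O)[C@@H](C)[C@H](C)CI | intermediate
9 | ethyl (2S,3R)-4-[4-(benzyloxy)-3-methoxyphenyl]-2,3-dimethylbutanoate | CCOC(=O)[C@@H](C)[C@H](C)Cc1ccc(OCc2ccccc2)c(OC)c1 | intermediate
10 | (2S,3R)-4-[4-(benzyloxy)-3-methoxyphenyl]-2,3-dimethylbutanoic acid | OC(=O)[C@@H](C)[C@H](C)Cc1ccc(OCc2ccccc2)c(OC)c1 | intermediate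
11 | (2S,3R)-7-(benzyloxy)-6-methoxy-2,3-dimethyl-3,4-dihydronaphthalen-1(2H)-one | O=C1[C@@H](C)[C@H](C)Cc2cc(OC)c(OCc3ccccc3)cc21 | intermediate
12 | (1R,2S,3R)-7-(benzyloxy)-6-methoxy-2,3-dimethyl-1,2,3,4-tetrahydronaphthalen-1-ol (major C1 epimer) | O[C@@H]1[C@@H](C)[C@H](C)Cc2cc(OC)c(OCc3ccccc3)cc21 | intermediate
13 | ethyl (S)-lactate | CCOC(=O)[C@H](C)O | starting material
14 | ethyl (R)-2-(4-bromo-2-methoxyphenoxy)propanoate | CCOC(=O)[C@@H](C)Oc1ccc(Br)cc1OC | intermediate
15 | (R)-2-(4-bromo-2-methoxyphenoxy)-N-methoxy-N-methylpropanamide | CON(C)C(=O)[C@@H](C)Oc1ccc(Br)cc1OC | intermediate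
16 | (R)-1-[4-(benzyloxy)-3-methoxyphenyl]-2-(4-bromo-2-methoxyphenoxy)propan-1-one | COc1cc(C(=O)[C@@H](C)Oc2ccc(Br)cc2OC)ccc1OCc1ccccc1 | intermediate
17 | (1S,2R)-1-[4-(benzyloxy)-3-methoxyphenyl]-2-(4-bromo-2-methoxyphenoxy)propan-1-ol | COc1cc([C@H](O)[C@@H](C)Oc2ccc(Br)cc2OC)ccc1OCc1ccccc1 | intermediate
18 | TBS ether of 17 | COc1cc([C@H](O[Si](C)(C)C(C)(C)C)[C@@H](C)Oc2ccc(Br)cc2OC)ccc1OCc1ccccc1 | intermediate
19 | fully protected coupled product (7S,8R; 1S,2S,3R) | COc1cc([C@H](O[Si](C)(C)C(C)(C)C)[C@@H](C)Oc2ccc([C@H]3c4cc(OCc5ccccc5)c(OC)cc4C[C@@H](C)[C@@H]3C)cc2OC)ccc1OCc1ccccc1 | intermediate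
20 | bis-benzyl ether of the target | COc1cc([C@H](O)[C@@H](C)Oc2ccc([C@H]3c4cc(OCc5ccccc5)c(OC)cc4C[C@@H](C)[C@@H]3C)cc2OC)ccc1OCc1ccccc1 | intermediate
21 | CID53359464 | COc1cc([C@H](O)[C@@H](C)Oc2ccc([C@H]3c4cc(O)c(OC)cc4C[C@@H](C)[C@@H]3C)cc2OC)ccc1O | target

---

**Total step count:** 18
**Longest linear sequence:** 10 (for example steps 1, 2, 3, 7, 8, 9, 10, 16, 17, 18; the lactone and side-chain branches are equally long)

**Three steps most likely to fail**
1. **Step 16 (proposed new coupling).** The risks are insufficient trans selectivity at C1, oxidation of the electron-rich benzylic radical followed by elimination to the dihydronaphthalene, and radical dimerisation. Fallback with known chemistry: reduce ester 9 to the aldehyde (DIBAL-H), add the aryllithium from O-silylated 3, and close the ring by acid-mediated Friedel–Crafts cycloalkylation of the benzylic alcohol (BF3·OEt2), the established entry to all-trans 1-aryl-2,3-dimethyltetralins. Then free the ring-B phenol and attach the side chain by Mitsunobu with 13, followed by the chemistry of steps 12–14 and debenzylation.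
2. **Step 9 (Friedel–Crafts acylation).** The risks are partial loss of the benzyl ether or incomplete cyclisation under acid. Fallback: Parham cyclisation, that is, NBS bromination of 9 para to the methoxy group, conversion of the ester to the Weinreb amide, then t-BuLi Br/Li exchange at −78 °C with intramolecular acylation. This gives tetralone 11 without any acid.
3. **Step 14 (chelation-controlled reduction).** The risk is a modest erythro/threo ratio if the aryloxy oxygen chelates poorly. Fallback: abandon substrate control and set C7 by catalyst control, using a CBS oxazaborolidine/borane reduction of 16 with the catalyst antipode that delivers the 7S carbinol.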